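The rate constants stand for no real mixture; no experiment stands behind them.

If Q comes off every J + D event and D binds Q, price each event in D before you reckon any yield.

- autumn: J 48 mM; D 58.0 mM; time 3.0 d
- spring: J 48 mM; D 75.0 mM; time 3.0 d

    J + Q → J.Q (k1 = 0.0029 M⁻¹ s⁻¹)
    J + D → Q + L (k2 = 1.3 × 10⁻⁴ M⁻¹ s⁻¹)
    D ⇌ E (K3 = 0.32, k3 = 4.2 × 10⁻⁵ s⁻¹)
    D + Q ⇌ D.Q, settled at all times (K4 = 65000 M⁻¹)

* part of the J that has reacted at the end, autumn
* part of the J that has reacted at the end, spring
* what raising the concentration of D from its lowest to its highest value here does to the part of the J that has reacted (changes below 5 percentage points count as none) (it falls / no change / it rises)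

Follow one Q through autumn. At the fork between free and bound, balance at the charged D holds 3800 bound for each free. Free Q has a half-life of 0.058 d against J with the charges as they stand, so at that balance and those charges a Q held on D has a half-life of about 217 d, far longer than the run. Count each event as taking two D, one into L and one into D.Q.

Work in fractions of the charge: X is the part of J reacted, r the D charged over the J charged, τ the product of k2, J charged and time.

Start with the main step. X = r(1−G)/(1−rG), with G = exp((r−1)τ). For autumn, r = 1.21 and τ = 1.62 give 69.9 %.

Add the trap. Now X = r(1−G)/(2−rG), with G = exp((r−2)τ), and autumn falls to 52.4 %. At this price D is the limiting reagent in autumn, since 58.0 mM is less than two per J charged.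

Add D ⇌ E. It relaxes with a half-life of 1.11 h in autumn, much shorter than the run, so take 75.8 % of the unbound pool as free D and shrink τ to 1.23. That gives the two-D yield, the X of an event that costs two D on the shrunken clock: 48.7 % for autumn.

Add J + Q last, and enter it as zero, on the long life of bound Q above. Spring, with r = 1.56, gets 59.7 %, a rise of 11 percentage points.

The forecast gives 49.6 % and 60.5 %, and says it rises, holding that “each J + D event uses two D, one reacting and one trapped as D.Q”. Its autumn figure stands above mine.

The flask gives 49.4 % in autumn and 60.2 % in spring: it rises, by 11 points. Autumn stands 0.70 points above the two-D yield, with J.Q at 0.765 % of the J charged at the end. Now take a neighbour of autumn charged with 35 mM of D: r = 0.729, and the same clock gives a two-D yield of 31.2 %. In that neighbour the flask holds L at 31.3 % and J.Q at 1.17 % of the J charged, and 32.5 % of its J has reacted.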